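**Plan**
- Retrosynthetic cuts: (i) the enone C=C (Claisen–Schmidt) to an acetophenone and a chroman-6-carbaldehyde; (ii) the C6–CHO bond (formylation para to O1); (iii) C3–H (ketone reduction); (iv) removal of C4 from between C4a and C3, which contracts the pyran ring to a furanone ring; (v) C3=O back to a benzylic CH2.
- Enabling feature: in the dihydropyran ring (O1, C2, C3, C4, C4a, C8a) the carbinol C3 lies between the benzylic C4H2 and the quaternary, O1-bearing C2. This is the β-aryl ketone retron of an aryl-migrating one-carbon homologation. Without C4 the B-ring is the commodity phenol 2,2-dimethyl-2,3-dihydro-1-benzofuran-7-ol, whose ring oxygen is O1 and whose 7-OH is the C8 phenol.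
- Forward order: the five-membered O-ring is present from the start; benzylic oxidation gives the benzofuran-3-one; one-carbon insertion expands it to the chroman-3-one; reduction, formylation at C6, and the chalcone is joined last.
- Stereochemistry: C3 (S) comes from a Corey–Bakshi–Shibata reduction with the (R)-catalyst (quaternary C2 as the large group); the (E)-alkene comes from thermodynamic E1cB dehydration.

Key step: step 3

Assumption: 2,2-dimethyl-2,3-dihydro-1-benzofuran-7-ol and 2,4-dihydroxyacetophenone are taken as commercial; the stereocentre of the target is read from the SMILES as (3S).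

**Step 1**
Reactants: 1 2,2-dimethyl-2,3-dihydro-1-benzofuran-7-ol
Product: 2 2,2-dimethyl-2,3-dihydro-1-benzofuran-7-yl pivalate
Conditions: PivCl, Et3N, DMAP (cat.), CH2Cl2, 0 °C → rt
Reagents that add atoms: pivaloyl chloride CC(C)(C)C(Cl)=O
Why: Acylation of the phenol (DMAP nucleophilic catalysis); the pivalate shields the phenol from Cr(VI) and makes O7 a weak donor, so that later electrophilic substitution is steered para to the ring oxygen.

**Step 2**
Reactants: 2 2,2-dimethyl-2,3-dihydro-1-benzofuran-7-yl pivalate
Product: 3 2,2-dimethyl-3-oxo-2,3-dihydro-1-benzofuran-7-yl pivalate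
Conditions: CrO3, AcOH/H2O, rt
Reagents that add atoms: chromium trioxide O=[Cr](=O)=O
Why: Chromic acid benzylic oxidation: C3 is the only benzylic CH2 and is activated by the ortho ring oxygen, and the quaternary C2 rules out aromatisation to a benzofuran, so the aryl ketone should be the end point (this oxidation is known on 7-O-acyl derivatives of this dihydrobenzofuran).

**Step 3**
Reactants: 3 2,2-dimethyl-3-oxo-2,3-dihydro-1-benzofuran-7-yl pivalate
Product: 5 2,2-dimethyl-3-oxochroman-8-yl pivalate, via α-trimethylsilyl ketone 4 (not isolated)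
Conditions: TMSCHN2 (2 M in hexanes), BF3·OEt2, CH2Cl2, −78 → 0 °C; then 1 M HCl, THF, rt
Reagents that add atoms: trimethylsilyldiazomethane C[Si](C)(C)C=[N+]=[N-]
Why: The BF3-activated C3 carbonyl is attacked by the nucleophilic carbon of TMSCHN2 to give a β-borato alkyldiazonium betaine, from which the aryl carbon C3a migrates to the diazo carbon as N2 leaves (Tiffeneau–Demjanov-type 1,2-shift); the furanone ring thereby becomes the pyranone ring with the new carbon as C4 between C4a and C3, and the α-silyl ketone 4 is protodesilylated on acidic work-up. The closest known reaction type is the Lewis-acid-promoted TMSCHN2 homologation of benzo-fused cyclic aryl ketones (1-indanone to 2-tetralone, 1-tetralone and 4-chromanone to their β-keto homologues). No ring is closed: the existing ring is enlarged by formal insertion of one carbon into the C(aryl)–C(=O) bond, so no cyclisation mode applies. No stereocentre is set: C4 of 4 is a transient racemic centre erased on desilylation, and 5 is achiral. The step needs aryl rather than C2 migration (C2 migration would give the chroman-4-one isomer) and a single insertion; the first should be secured by the electron-rich, ortho-oxygenated aryl group migrating through a phenonium-like transition state while C2 is quaternary, inductively deactivated by O1 and sterically opposed to the Me3Si-bearing terminus, the second by the bulk of the α-silyl ketone, and relief of the strain of the benzofuranone should favour expansion over silyl epoxide formation.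

**Step 4**
Reactants: 5 2,2-dimethyl-3-oxochroman-8-yl pivalate
Product: 6 (3S)-3-hydroxy-2,2-dimethylchroman-8-yl pivalate
Conditions: (R)-2-methyl-CBS-oxazaborolidine (15 mol%), BH3·SMe2, THF, −20 °C; MeOH quench
Reagents that add atoms: none
Why: Corey–Bakshi–Shibata reduction: the ketone should bind the catalyst boron anti to the quaternary, O1-bearing C2 (large group) and syn to the C4 methylene (small group), so the (R)-catalyst should deliver hydride to the face that gives the (3S)-alcohol, the mirror image of the (S)-catalyst/tert-alkyl methyl ketone outcome.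

**Step 5**
Reactants: 6 (3S)-3-hydroxy-2,2-dimethylchroman-8-yl pivalate
Product: 7 (3S)-3-acetoxy-2,2-dimethylchroman-8-yl pivalate
Conditions: Ac2O, pyridine, DMAP (cat.), CH2Cl2, rt
Reagents that add atoms: acetic anhydride CC(=O)OC(C)=O
Why: Standard DMAP-catalysed acetylation that protects the secondary alcohol from dichloromethyl methyl ether and TiCl4; the C3–O bond is not broken, so the configuration is kept.

**Step 6**
Reactants: 7 (3S)-3-acetoxy-2,2-dimethylchroman-8-yl pivalate
Product: 8 (3S)-3-acetoxy-6-formyl-2,2-dimethylchroman-8-yl pivalate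
Conditions: Cl2CHOMe, TiCl4, CH2Cl2, −20 → 0 °C; then ice–water
Reagents that add atoms: dichloromethyl methyl ether COC(Cl)Cl; water O
Why: Rieche formylation (Friedel–Crafts-type attack of the methoxychlorocarbenium ion, then hydrolysis): the ring ether oxygen is the only strong donor, both its ortho positions are substituted and the ester-masked O8 directs only weakly, so attack should occur at C6, para to O1, as in the para-to-ether substitution of guaiacol esters.

**Step 7**
Reactants: 9 2,4-dihydroxyacetophenone
Product: 10 1-[2-hydroxy-4-(methoxymethoxy)phenyl]ethan-1-one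
Conditions: MOMCl, K2CO3, acetone, 0 °C → rt
Reagents that add atoms: chloromethyl methyl ether COCCl
Why: Williamson-type O-alkylation: the 4-OH is the free, more acidic phenol whereas the 2-OH is locked in a hydrogen bond to the ketone, so mono-protection at O4 should result.

**Step 8**
Reactants: 8 (3S)-3-acetoxy-6-formyl-2,2-dimethylchroman-8-yl pivalate; 10 1-[2-hydroxy-4-(methoxymethoxy)phenyl]ethan-1-one
Product: 12 (E)-3-[(3S)-3,8-dihydroxy-2,2-dimethylchroman-6-yl]-1-[2-hydroxy-4-(methoxymethoxy)phenyl]prop-2-en-1-one, via dihydroxy aldehyde 11 (not isolated)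
Conditions: KOH (50% aq., excess), EtOH, 0 °C → rt; then 1 M HCl to pH 5, 0 °C
Reagents that add atoms: none
Why: Saponification of both esters followed by Claisen–Schmidt condensation (aldol addition of the methyl ketone enolate, E1cB dehydration) should give the thermodynamically favoured (E)-enone; the C8 phenoxide is meta to the formyl group and does not deactivate it, the MOM acetal is base-stable, and C3 is not acidic so its configuration is untouched.

**Step 9**
Reactants: 12 (E)-3-[(3S)-3,8-dihydroxy-2,2-dimethylchroman-6-yl]-1-[2-hydroxy-4-(methoxymethoxy)phenyl]prop-2-en-1-one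
Product: 13 (E)-1-(2,4-dihydroxyphenyl)-3-[(3S)-3,8-dihydroxy-2,2-dimethylchroman-6-yl]prop-2-en-1-one
Conditions: 3 M HCl, MeOH, 40 °C, short reaction time
Reagents that add atoms: none
Why: Acid-catalysed acetal exchange should remove the MOM group as dimethoxymethane under conditions to which the secondary alcohol, the phenols and the (E)-enone are inert, the short reaction time limiting cyclisation of the 2'-hydroxychalcone to the flavanone.

**Compound list**
1 | 2,2-dimethyl-2,3-dihydro-1-benzofuran-7-ol | CC1(C)Cc2cccc(O)c2O1 | starting material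
2 | 2,2-dimethyl-2,3-dihydro-1-benzofuran-7-yl pivalate | CC1(C)Cc2cccc(OC(=O)C(C)(C)C)c2O1 | intermediate
3 | 2,2-dimethyl-3-oxo-2,3-dihydro-1-benzofuran-7-yl pivalate | CC1(C)Oc2c(OC(=O)C(C)(C)C)cccc2C1=O | intermediate
4 | 2,2-dimethyl-3-oxo-4-(trimethylsilyl)chroman-8-yl pivalate (racemic at C4, not isolated) | CC1(C)Oc2c(OC(=O)C(C)(C)C)cccc2C([Si](C)(C)C)C1=O | intermediate
5 | 2,2-dimethyl-3-oxochroman-8-yl pivalate | CC1(C)Oc2c(OC(=O)C(C)(C)C)cccc2CC1=O | intermediate
6 | (3S)-3-hydroxy-2,2-dimethylchroman-8-yl pivalate | CC1(C)Oc2c(OC(=O)C(C)(C)C)cccc2C[C@@H]1O | intermediate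
7 | (3S)-3-acetoxy-2,2-dimethylchroman-8-yl pivalate | CC1(C)Oc2c(OC(=O)C(C)(C)C)cccc2C[C@@H]1OC(C)=O | intermediate
8 | (3S)-3-acetoxy-6-formyl-2,2-dimethylchroman-8-yl pivalate | CC1(C)Oc2c(OC(=O)C(C)(C)C)cc(C=O)cc2C[C@@H]1OC(C)=O | intermediate
9 | 2,4-dihydroxyacetophenone | CC(=O)c1ccc(O)cc1O | starting material
10 | 1-[2-hydroxy-4-(methoxymethoxy)phenyl]ethan-1-one | COCOc1ccc(C(C)=O)c(O)c1 | intermediate
11 | (3S)-3,8-dihydroxy-2,2-dimethylchroman-6-carbaldehyde (not isolated) | CC1(C)Oc2c(O)cc(C=O)cc2C[C@@H]1O | intermediate
12 | (E)-3-[(3S)-3,8-dihydroxy-2,2-dimethylchroman-6-yl]-1-[2-hydroxy-4-(methoxymethoxy)phenyl]prop-2-en-1-one | CC1(C)Oc2c(O)cc(/C=C/C(=O)c3ccc(OCOC)cc3O)cc2C[C@@H]1O | intermediate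
13 | (E)-1-(2,4-dihydroxyphenyl)-3-[(3S)-3,8-dihydroxy-2,2-dimethylchroman-6-yl]prop-2-en-1-one | CC1(C)Oc2c(O)cc(/C=C/C(=O)c3ccc(O)cc3O)cc2C[C@@H]1O | target

**Totals**
Total step count: 9. Longest linear sequence: 8 (steps 1–6, 8, 9); step 7 is a one-step side branch.

**Steps most likely to fail**

Step 3 (ring expansion). The diazoalkane may add only sluggishly to a carbonyl that is flanked by a quaternary carbon and conjugated with O1, the reaction may stop at the silyl epoxide, or C2 may migrate in place of the aryl group. Fallback, from 3 back to 5: Wittig methylenation of 3 (Ph3P=CH2, THF; the ketone has no α-hydrogen, so enolisation cannot compete) would give 2,2-dimethyl-3-methylidene-2,3-dihydro-1-benzofuran-7-yl pivalate F1. Treatment of F1 with hydroxy(tosyloxy)iodobenzene in 95% MeOH, then dilute HCl, should give 5. The mechanism is iodonium addition to the exocyclic alkene, methanol capture at the benzylic carbon, and 1,2-aryl shift with loss of iodobenzene. This oxidative ring expansion is known for 1-methylideneindanes going to 2-tetralones.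

Step 6 (formylation). The ester-deactivated ring may react slowly, so that Lewis-acid-induced ionisation of the C3 acetate with O1 participation (ring contraction, loss of configuration) or attack at other ring positions competes. Fallback, from 6 back to 12, without a strong Lewis acid and without step 5: bromination of 6 with NBS in MeCN, para to the ring oxygen, would give (3S)-6-bromo-3-hydroxy-2,2-dimethylchroman-8-yl pivalate F2. Palladium-catalysed reductive carbonylation of F2 (Pd(OAc)2, di(1-adamantyl)-n-butylphosphine, CO/H2, TMEDA, toluene, 100 °C) would give (3S)-6-formyl-3-hydroxy-2,2-dimethylchroman-8-yl pivalate F3. F3 would then be used in place of 8 under the conditions of step 8, passing through 11 to 12.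

Step 4 (asymmetric reduction). Facial selectivity may be poor if borane coordination to O1 or uncatalysed reduction erodes the distinction between the two flanks of the ketone. Fallback, from 5 back to 6, by a reagent-controlled epoxidation:
- Enolisation is possible only towards C4, so Tf2O with 2,6-di-tert-butyl-4-methylpyridine in CH2Cl2 should give 2,2-dimethyl-3-(trifluoromethylsulfonyloxy)-2H-chromen-8-yl pivalate F4.
- Palladium-catalysed formate reduction (Pd(OAc)2, PPh3, HCO2H, Et3N, DMF, 60 °C) would give 2,2-dimethyl-2H-chromen-8-yl pivalate F5.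
- Jacobsen–Katsuki epoxidation with the (S,S)-Mn(salen) catalyst (NaOCl, 4-phenylpyridine N-oxide, CH2Cl2, 0 °C), on the substrate class for which it is most dependable, should give (3S,4S)-3,4-epoxy-2,2-dimethylchroman-8-yl pivalate F6.
- Regioselective hydrogenolysis of the benzylic C4–O bond (H2, Pd/C, EtOAc) would leave the C3–O bond intact and return 6.

**Further compounds**
F1 | step 3 | 2,2-dimethyl-3-methylidene-2,3-dihydro-1-benzofuran-7-yl pivalate | C=C1c2cccc(OC(=O)C(C)(C)C)c2OC1(C)C
F2 | step 6 | (3S)-6-bromo-3-hydroxy-2,2-dimethylchroman-8-yl pivalate | CC1(C)Oc2c(OC(=O)C(C)(C)C)cc(Br)cc2C[C@@H]1O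
F3 | step 6 | (3S)-6-formyl-3-hydroxy-2,2-dimethylchroman-8-yl pivalate | CC1(C)Oc2c(OC(=O)C(C)(C)C)cc(C=O)cc2C[C@@H]1O
F4 | step 4 | 2,2-dimethyl-3-(trifluoromethylsulfonyloxy)-2H-chromen-8-yl pivalate | CC1(C)Oc2c(OC(=O)C(C)(C)C)cccc2C=C1OS(=O)(=O)C(F)(F)F
F5 | step 4 | 2,2-dimethyl-2H-chromen-8-yl pivalate | CC1(C)Oc2c(OC(=O)C(C)(C)C)cccc2C=C1
F6 | step 4 | (3S,4S)-3,4-epoxy-2,2-dimethylchroman-8-yl pivalate | CC1(C)Oc2c(OC(=O)C(C)(C)C)cccc2[C@@H]2O[C@H]12
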